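## Structural features

Hierochin B is a 2,3-dihydrobenzofuran in which benzene ring A (C3a, C4–C7, C7a) is fused to a five-membered ring made of O1, C2, C3, C3a and C7a. C2 carries the 3,4-dimethoxyphenyl group (ring B) and the ring oxygen; C3 carries the hydroxymethyl arm and is bonded to C3a. Ring A has a methoxy group at C7, next to the oxygen-bearing C7a, and an (E)-3-hydroxyprop-1-enyl chain at C5. The only stereocentres, C2 (S) and C3 (R), are adjacent benzylic methines with the aryl group and the CH2OH arm trans. The O1–C2 bond is a benzylic ether para to a methoxy donor and ionises in acid, the cinnamyl alcohol is sensitive to acid and oxidants, and both arenes are electron-rich. The real difficulty is fixing the absolute configuration of two contiguous centres, since the trans relationship itself is the more stable one. The key step uses the fact that C2 and C3 are neighbouring CH units each bonded to exactly one aryl ring: a two-carbon alkenylboron unit takes ring B at C2 by migration from boron and ring A at C3 from palladium, and the boron left on C2 later becomes the site of the O1–C2 bond.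

## Logic of the disconnections

**18 ⇒ 17 ⇒ 16.** The side-chain C=C bond at C5 is cut after the allylic alcohol is traced back to an ester. This chain is the most fragile part and is therefore made last. The cut reduces the chain to a formyl group. The forward steps must give only the E alkene, tolerate a free primary alcohol and reduce the ester without touching the alkene.

**16 ⇒ 15.** No skeletal bond is cut; the aldehyde and the primary alcohol are masked as cyclic acetal and alkyl silyl ether. One acid treatment has to remove both, under conditions too mild to open O1–C2.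

**15 ⇒ 14.** The O1–C2 bond is cut. It is the ring bond that can be closed stereospecifically from an sp3 carbinol, and cutting it opens the heterocycle to a chain with a phenol and a secondary benzylic alcohol. The forward closure is an SN2 displacement with inversion, so 14 needs the anti relationship, a free phenol and a masked primary alcohol. The phenol must therefore be freed without acid, which would strip the primary silyl ether and ionise the benzylic alcohol.

**14 ⇒ 13.** The C2–O bond is traced back to C2–B and the phenol to its aryl silyl ether. Boron is what makes the next cut possible, and its oxidation goes with retention. The aryl silyl ether in 13 replaces an acetal-type phenol ether because alkaline peroxide cleaves it in the same operation, while the alkyl silyl ether and the acetal survive base.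

**13 ⇒ 11 + 6 + 9.** Two bonds are cut: C2 to ring B and C3–C3a. This is the strategic cut, because it reduces 13 to three simple pieces and creates both stereocentres in one convergent step. The forward step must add the two aryl groups anti across the Z alkene of 6, with the face chosen by the catalyst, and must tolerate the ortho silyloxy group of 9 and the bromide it releases.

**6 ⇒ 2 + 4 (through 5); 2 ⇒ 1; 4 ⇒ 3.** The C–B bond is cut back to a terminal alkyne and the boron ligand to its diol. The demand is Z geometry, which an ordinary syn hydroboration cannot give, so a trans-hydroboration is needed, followed by ligand exchange without isomerisation.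

**9 ⇒ 8 ⇒ 7.** Only protecting groups are removed. The aldehyde must be masked before the peroxide step, and the acetal must be put on without acid that would endanger the aryl silyl ether.

**11 ⇒ 10.** The C–Li bond comes from C–Br by halogen–lithium exchange, which must not leave lithium halide in the mixture.

## Other disconnections considered

**Alternative 1:** The cut is at C3–C3a and at the C–O bond of the hydroxymethyl arm, with O1–C2 made first. In the forward direction, [Ir(cod)Cl]2 (monovalent iridium) with a phosphoramidite would etherify 5-iodovanillin with a 3,4-dimethoxycinnamyl carbonate to the branched ether A2, which sets C2. Bu3SnH with TEMPO would then turn the aryl iodide of A2 into a radical that closes 5-exo onto the vinyl group, and TEMPO would cap the primary radical to give A1.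
- In its favour: C2 comes from well-understood catalysis, the aldehyde needs no protection, and ring closure and oxygenation happen in one step. N–O cleavage of A1 would lead to the same aldehyde as 16.
- Against it here: C3 is set only by the conformational preference of the radical transition state, not stereospecifically. The phenoxide of 5-iodovanillin is hindered on both sides and electron-poor. A2 is an allylic and p-alkoxybenzylic ether that can ionise and racemise. Tin is used in stoichiometric amount.
- Comparison: both plans put O1 on C2 and ring A on C3, but this one closes O1–C2 first and relies on substrate control for C3, where the chosen plan uses catalyst control plus two stereospecific events. On enantiocontrol at C2 it is the equal of the chosen plan. On step count (roughly six operations against eleven) and protecting-group economy it is the better. On diastereocontrol at C3 and reagent toxicity it is the weaker.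

**Alternative 2:** The cut is at C3a–C7a and C6–C7, so ring A does not exist before the key step. In the forward direction, Ph3PAuNTf2 (monovalent gold) would activate the ethynyl ether of the furan A4. The furan carbon would attack the oxygen-bearing alkyne carbon, closing the dihydrofuran, and the furan would reorganise into the benzene ring with its oxygen ending on C7 as the phenol of A3.
- In its favour: the step is an isomerisation with complete atom economy, builds two rings at once, leaves the existing stereocentres untouched, and fixes the ring A pattern by connectivity alone.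
- Against it here: the stereochemical problem is only moved to the open-chain A4, whose two centres need their own asymmetric chemistry. The ethynyl ether of a p-alkoxybenzylic secondary alcohol is hard to make and prone to hydration and ionisation. Oxygen-substituted alkynes are unusual partners in this cascade. A3 still needs phenol methylation, differentiation of two identical silyl ethers, oxidation at C5 and the same olefination and reduction.
- Comparison: ring A is built here and bought in the chosen plan. The mechanism is a cationic gold cascade against a palladium-induced 1,2-shift. The alternative is the better on atom economy of the key step and on freedom from aryl halides and organolithiums, and the equal on regiochemical certainty of ring A. It is expected to be longer overall and does not itself create any stereocentre.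

**Alternative 3:** The cut is at C3a–C4 and C7–C7a; ring A is built onto an intact five-membered ring. In the forward direction, the silyl ketene acetal A7 of the trans lactone A8 would add to methyl 3-bromocoumalate A6 on heating, and the bicyclic adduct would lose CO2 and then silanol to give the arene A5.
- In its favour: both stereocentres reside in a trans-disubstituted butyrolactone A8, a well-studied motif whose trans form is also the stable one. The polarised cycloaddition should be regioselective and is driven by aromatisation. No precious metal or ortho-hindered coupling is needed.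
- Against it here: A7 carries a benzylic C2–O bond and an allylic C3, so heating risks ring opening or elimination. C7 arrives as a bromide and must be exchanged for methoxy by copper-mediated methoxylation on an advanced intermediate. The ester needs redox adjustment before olefination. Enantiopure A8 costs several steps.
- Comparison: once A8 is in hand, stereochemical security equals that of the chosen plan, and the key step is cheaper and simpler, which is a point in its favour. The chosen plan creates both centres in the convergent step and needs fewer operations before and after it.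

Key step: step 6

Remarks on the chemistry:
- The absolute sense of induction of the ferrocenyl bisphosphine is assumed; if the (1S,2S) boronate were favoured, the antipodal ligand, equally available, would be used.
- Diol 4 is made in one step because its commercial supply is not assumed.
- Consistency check: anti addition to the Z alkene gives (1R,2R)-13, oxidation retains, and closure inverts C2, which leads to (2S,3R), trans, as in the target.

## Route

Step 1
Reactants: 1 propargyl alcohol
Product: 2 tert-butyldimethyl(prop-2-yn-1-yloxy)silane
Conditions: TBSCl, imidazole, CH2Cl2, 0 °C → rt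
Reagents that add atoms: tert-butyldimethylsilyl chloride, CC(C)(C)[Si](C)(C)Cl
Why: Standard silylation of a primary alcohol; the silyl ether withstands the borane, organolithium and basic peroxide used later.

Step 2
Reactants: 3 acenaphthoquinone
Product: 4 cis-1,2-dimethyl-1,2-dihydroacenaphthylene-1,2-diol (meso)
Conditions: AlMe3 (3 equiv), toluene, 0 °C → rt; H2O
Reagents that add atoms: trimethylaluminium, C[Al](C)C
Why: Double 1,2-addition of methylaluminium to the diketone; the second methyl is expected to enter anti to the bulky aluminium alkoxide formed first, so the cis diol should predominate and is purified by crystallisation.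

Step 3
Reactants: 2 tert-butyldimethyl(prop-2-yn-1-yloxy)silane; 4 cis-1,2-dimethyl-1,2-dihydroacenaphthylene-1,2-diol
Product: 6 (Z)-3-(tert-butyldimethylsilyloxy)prop-1-enyl B(mac) boronic ester, via (Z)-alkenyl catechol boronate 5 (not isolated)
Conditions: catecholborane, [Rh(cod)Cl]2 (1.5 mol %), P(i-Pr)3 (6 mol %), Et3N, cyclohexane, rt; then 4, rt
Reagents that add atoms: catecholborane, B1Oc2ccccc2O1
Why: Rhodium-catalysed trans-hydroboration of a terminal alkyne through a vinylidene intermediate places H and B anti and gives the Z alkenylboronate; the labile catechol ester is then exchanged for the rigid tertiary diol by transesterification, which does not touch the double bond.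

Step 4
Reactants: 7 5-bromovanillin
Product: 8 3-bromo-4-(tert-butyldimethylsilyloxy)-5-methoxybenzaldehyde
Conditions: TBSCl, imidazole, DMF, rt
Reagents that add atoms: tert-butyldimethylsilyl chloride, CC(C)(C)[Si](C)(C)Cl
Why: Silylation of the acidic phenol; an aryl silyl ether is stable to acid and organometallics but is cleaved by aqueous hydroxide, which is the orthogonality needed in step 7.

Step 5
Reactants: 8 3-bromo-4-(tert-butyldimethylsilyloxy)-5-methoxybenzaldehyde
Product: 9 2-[3-bromo-4-(tert-butyldimethylsilyloxy)-5-methoxyphenyl]-1,3-dioxolane
Conditions: (Me3SiOCH2)2, Me3SiOTf (5 mol %), CH2Cl2, −78 → −20 °C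
Reagents that add atoms: 1,2-bis(trimethylsilyloxy)ethane, C[Si](C)(C)OCCO[Si](C)(C)C
Why: Aprotic acetalisation with the bis-silyl ether of ethylene glycol under silyl triflate catalysis; the low temperature and absence of protic acid spare the aryl silyl ether, and the acetal shields the aldehyde from peroxide in step 7.

Step 6
Reactants: 10 4-bromo-1,2-dimethoxybenzene; 6 (Z)-3-(tert-butyldimethylsilyloxy)prop-1-enyl B(mac) boronic ester; 9 2-[3-bromo-4-(tert-butyldimethylsilyloxy)-5-methoxyphenyl]-1,3-dioxolane
Product: 13 anti (1R,2R) secondary benzylic B(mac) boronate carrying both aryl groups, via 3,4-dimethoxyphenyllithium 11 (not isolated), via lithium aryl alkenyl boronate complex 12 (not isolated)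
Conditions: 10, n-BuLi (1.0 equiv), THF, −78 °C; 6 (1.05 equiv), −78 °C → rt; evaporate; 9 (1.1 equiv), Pd(OAc)2 (3 mol %), 1,1′-bis[bis(3,5-dimethylphenyl)phosphino]-2,2′-bis[(dimethylamino)(phenyl)methyl]ferrocene (Mandyphos type, single enantiomer, 3.6 mol %), KOTf (2 equiv), THF, 60 °C
Reagents that add atoms: none
Why: Bromine–lithium exchange gives 11, which adds to the trigonal boron of 6 to form the tetracoordinate boronate 12; evaporation removes 1-bromobutane so that no halide accompanies 12. Zerovalent palladium, formed from Pd(OAc)2 (divalent palladium) and the bisphosphine, inserts into the C–Br bond of 9, and KOTf removes the bromide as KBr so that a cationic arylpalladium can bind the alkene of 12. Binding triggers a 1,2-metallate shift in which the 3,4-dimethoxyphenyl group moves from boron to C2 anti to palladium, which becomes bonded to C3; reductive elimination with retention then forms C3–C3a. The closest known reaction type is the enantioselective palladium-catalysed conjunctive cross-coupling of β-substituted alkenyl B(mac) boronates with aryllithiums and aryl electrophiles, in which aryl bromides are used with a triflate salt. No ring is closed. C3 is controlled by the chiral bisphosphine, which chooses the alkene face that palladium binds; C2 follows from the stereospecific anti migration, so the Z geometry of 6 becomes the anti (1R,2R) relationship. The step needs the metallate shift to win over direct Suzuki–Miyaura-type transfer from boron and over β-hydride or β-silyloxy elimination; the hindered electron-rich diol ligand on boron, the wide-bite-angle bisphosphine and the poor leaving ability of the silyloxy group are expected to secure this, and the non-coordinating ortho silyl ether of 9 leaves the vacant site on palladium free.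

Step 7
Reactants: 13 anti (1R,2R) secondary benzylic B(mac) boronate
Product: 14 (1R,2R)-3-(tert-butyldimethylsilyloxy)-1-(3,4-dimethoxyphenyl)-2-[5-(1,3-dioxolan-2-yl)-2-hydroxy-3-methoxyphenyl]propan-1-ol
Conditions: 30% H2O2, 3 M NaOH, THF, 0 °C → rt
Reagents that add atoms: hydrogen peroxide, OO
Why: Hydroperoxide adds to boron and carbon migrates to oxygen with retention at C1 (boronate oxidation); the same aqueous hydroxide cleaves the aryl silyl ether, because phenoxide is a good leaving group on silicon, while the alkyl silyl ether and the acetal are stable to base and the acetal prevents Dakin oxidation.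

Step 8
Reactants: 14 (1R,2R)-3-(tert-butyldimethylsilyloxy)-1-(3,4-dimethoxyphenyl)-2-[5-(1,3-dioxolan-2-yl)-2-hydroxy-3-methoxyphenyl]propan-1-ol
Product: 15 (2S,3R)-3-[(tert-butyldimethylsilyloxy)methyl]-2-(3,4-dimethoxyphenyl)-5-(1,3-dioxolan-2-yl)-7-methoxy-2,3-dihydrobenzofuran
Conditions: PPh3, DIAD, toluene/THF, 0 °C → rt
Reagents that add atoms: none
Why: Intramolecular Mitsunobu etherification: the benzylic alcohol is activated as its alkoxyphosphonium ion and displaced by the phenol oxygen in a 5-exo-tet SN2 closure with inversion at C2, which turns the anti precursor into the trans ring; any leakage through the benzylic cation should converge on the same, more stable trans isomer.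

Step 9
Reactants: 15 (2S,3R)-3-[(tert-butyldimethylsilyloxy)methyl]-2-(3,4-dimethoxyphenyl)-5-(1,3-dioxolan-2-yl)-7-methoxy-2,3-dihydrobenzofuran
Product: 16 (2S,3R)-2-(3,4-dimethoxyphenyl)-3-(hydroxymethyl)-7-methoxy-2,3-dihydrobenzofuran-5-carbaldehyde
Conditions: 1 M HCl, THF, rt
Reagents that add atoms: water, O
Why: Acid hydrolysis of the cyclic acetal and of the primary alkyl silyl ether in one operation; dilute acid at room temperature should leave O1–C2 closed, and reversible opening would in any case return the trans isomer.

Step 10
Reactants: 16 (2S,3R)-2-(3,4-dimethoxyphenyl)-3-(hydroxymethyl)-7-methoxy-2,3-dihydrobenzofuran-5-carbaldehyde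
Product: 17 ethyl (E)-3-[(2S,3R)-2-(3,4-dimethoxyphenyl)-3-(hydroxymethyl)-7-methoxy-2,3-dihydrobenzofuran-5-yl]prop-2-enoate
Conditions: Ph3P=CHCO2Et, toluene, 80 °C
Reagents that add atoms: ethyl (triphenylphosphoranylidene)acetate, CCOC(=O)C=P(c1ccccc1)(c1ccccc1)c1ccccc1
Why: Wittig reaction of a stabilised ylide, which is E-selective with aromatic aldehydes and tolerates the free primary alcohol.

Step 11
Reactants: 17 ethyl (E)-3-[(2S,3R)-2-(3,4-dimethoxyphenyl)-3-(hydroxymethyl)-7-methoxy-2,3-dihydrobenzofuran-5-yl]prop-2-enoate
Product: 18 Hierochin B
Conditions: DIBAL-H (4.5 equiv), CH2Cl2, −78 → 0 °C; aqueous work-up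
Reagents that add atoms: none
Why: DIBAL-H reduces the conjugated ester by 1,2-hydride delivery to the allylic alcohol without touching the alkene; the free hydroxyl only consumes one equivalent as its aluminium alkoxide.

## Compound list

1 | propargyl alcohol | C#CCO | starting material
2 | tert-butyldimethyl(prop-2-yn-1-yloxy)silane | C#CCO[Si](C)(C)C(C)(C)C | intermediate
3 | acenaphthoquinone | O=C1C(=O)c2cccc3cccc1c23 | starting material
4 | cis-1,2-dimethyl-1,2-dihydroacenaphthylene-1,2-diol (meso) | O[C@@]1(C)c2cccc3cccc(c23)[C@@]1(C)O | intermediate
5 | 2-[(Z)-3-(tert-butyldimethylsilyloxy)prop-1-enyl]-1,3,2-benzodioxaborole | CC(C)(C)[Si](C)(C)OC/C=C\B1Oc2ccccc2O1 | intermediate (not isolated)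
6 | (Z)-3-(tert-butyldimethylsilyloxy)prop-1-enyl B(mac) boronic ester | CC(C)(C)[Si](C)(C)OC/C=C\B1O[C@@]2(C)c3cccc4cccc(c34)[C@@]2(C)O1 | intermediate
7 | 5-bromovanillin | COc1cc(C=O)cc(Br)c1O | starting material
8 | 3-bromo-4-(tert-butyldimethylsilyloxy)-5-methoxybenzaldehyde | COc1cc(C=O)cc(Br)c1O[Si](C)(C)C(C)(C)C | intermediate
9 | 2-[3-bromo-4-(tert-butyldimethylsilyloxy)-5-methoxyphenyl]-1,3-dioxolane | COc1cc(C2OCCO2)cc(Br)c1O[Si](C)(C)C(C)(C)C | intermediate
10 | 4-bromo-1,2-dimethoxybenzene | COc1ccc(Br)cc1OC | starting material
11 | 3,4-dimethoxyphenyllithium | [Li]c1ccc(OC)c(OC)c1 | intermediate (not isolated)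
12 | lithium (3,4-dimethoxyphenyl)[(Z)-3-(tert-butyldimethylsilyloxy)prop-1-enyl] B(mac) boronate (configuration at boron not defined) | [Li+].COc1ccc(cc1OC)[B-]1(/C=C\CO[Si](C)(C)C(C)(C)C)O[C@@]2(C)c3cccc4cccc(c34)[C@@]2(C)O1 | intermediate (not isolated)
13 | (1R,2R)-3-(tert-butyldimethylsilyloxy)-2-[2-(tert-butyldimethylsilyloxy)-5-(1,3-dioxolan-2-yl)-3-methoxyphenyl]-1-(3,4-dimethoxyphenyl)propyl B(mac) boronate (anti) | COc1ccc([C@H](B2O[C@@]3(C)c4cccc5cccc(c45)[C@@]3(C)O2)[C@@H](CO[Si](C)(C)C(C)(C)C)c2cc(C3OCCO3)cc(OC)c2O[Si](C)(C)C(C)(C)C)cc1OC | intermediate
14 | (1R,2R)-3-(tert-butyldimethylsilyloxy)-1-(3,4-dimethoxyphenyl)-2-[5-(1,3-dioxolan-2-yl)-2-hydroxy-3-methoxyphenyl]propan-1-ol | COc1ccc([C@H](O)[C@@H](CO[Si](C)(C)C(C)(C)C)c2cc(C3OCCO3)cc(OC)c2O)cc1OC | intermediate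
15 | (2S,3R)-3-[(tert-butyldimethylsilyloxy)methyl]-2-(3,4-dimethoxyphenyl)-5-(1,3-dioxolan-2-yl)-7-methoxy-2,3-dihydrobenzofuran (trans) | COc1ccc([C@H]2Oc3c(OC)cc(C4OCCO4)cc3[C@@H]2CO[Si](C)(C)C(C)(C)C)cc1OC | intermediate
16 | (2S,3R)-2-(3,4-dimethoxyphenyl)-3-(hydroxymethyl)-7-methoxy-2,3-dihydrobenzofuran-5-carbaldehyde | COc1ccc([C@H]2Oc3c(OC)cc(C=O)cc3[C@@H]2CO)cc1OC | intermediate
17 | ethyl (E)-3-[(2S,3R)-2-(3,4-dimethoxyphenyl)-3-(hydroxymethyl)-7-methoxy-2,3-dihydrobenzofuran-5-yl]prop-2-enoate | COc1ccc([C@H]2Oc3c(OC)cc(/C=C/C(=O)OCC)cc3[C@@H]2CO)cc1OC | intermediate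
18 | Hierochin B, (E)-3-[(2S,3R)-2-(3,4-dimethoxyphenyl)-3-(hydroxymethyl)-7-methoxy-2,3-dihydrobenzofuran-5-yl]prop-2-en-1-ol | COc1ccc([C@H]2Oc3c(OC)cc(/C=C/CO)cc3[C@@H]2CO)cc1OC | target

## Step count and least certain steps

Total: 11 steps. Longest linear sequence: 8 steps (7 → 8 → 9 → 13 → 14 → 15 → 16 → 17 → 18; the branches from 1 and from 3 are equally long).

**Step 6 (key step).** The most likely failure is that the catalytic cycle stalls or diverts. Oxidative addition and alkene binding at the hindered, electron-rich ortho-silyloxy aryl bromide may be slow, so that direct transfer of a group from boron to palladium or β-elimination from the alkylpalladium takes over. The fallback abandons the boron chemistry, sets C2 by allylic etherification and C3 by radical cyclisation, and runs from 7 to 16.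
- The lithium phenoxide of 7 (LiOt-Bu) would be allylated with (E)-3-(3,4-dimethoxyphenyl)prop-2-en-1-yl methyl carbonate F1, made from commercial (E)-3,4-dimethoxycinnamyl alcohol and methyl chloroformate with pyridine. The catalyst would be [Ir(cod)Cl]2 with a binaphthol-derived bis(1-phenylethyl)amine phosphoramidite in THF, and the product the branched ether (S)-3-bromo-4-{[1-(3,4-dimethoxyphenyl)prop-2-en-1-yl]oxy}-5-methoxybenzaldehyde F2.
- Bu3SnH and TEMPO in toluene at 80 °C would turn the aryl bromide into an aryl radical that closes 5-exo onto the vinyl group, preferentially trans to the aryl group. TEMPO would cap the primary radical to give (2S,3R)-2-(3,4-dimethoxyphenyl)-7-methoxy-3-{[(2,2,6,6-tetramethylpiperidin-1-yl)oxy]methyl}-2,3-dihydrobenzofuran-5-carbaldehyde F3, from which any cis isomer would be removed by chromatography.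
- Zn in AcOH/THF/H2O would cleave the N–O bond and rejoin the route at 16.

**Step 3.** The most likely failure is erosion of the Z geometry, either by competing ordinary syn hydroboration when the vinylidene pathway is slow or by isomerisation during ligand exchange; an E contaminant would end as the wrong diastereomer after step 6. The fallback makes the Z alkene by syn hydrozirconation of an alkynylboronate and runs from 2 to 6.
- Deprotonation of 2 (n-BuLi, THF, −78 °C), addition of B(Oi-Pr)3 and anhydrous HCl in Et2O would give diisopropyl [3-(tert-butyldimethylsilyloxy)prop-1-yn-1-yl]boronate F4.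
- Diol 4 would displace isopropanol to give 3-(tert-butyldimethylsilyloxy)prop-1-yn-1-yl B(mac) boronic ester F5.
- Cp2Zr(H)Cl in THF would add H and Zr syn with zirconium on the boron-bearing carbon, and protonolysis with water, with retention, would give 6.

**Step 7.** The most likely failure is incomplete cleavage of the hindered aryl silyl ether, or oxidative degradation of the freed electron-rich phenolate by alkaline peroxide, including Dakin-type oxidation if the acetal is lost. The fallback separates the two events and avoids peroxide, running from 13 to 14.
- Anhydrous trimethylamine N-oxide in THF at 60 °C would oxidise C–B with retention under neutral conditions to (1R,2R)-3-(tert-butyldimethylsilyloxy)-2-[2-(tert-butyldimethylsilyloxy)-5-(1,3-dioxolan-2-yl)-3-methoxyphenyl]-1-(3,4-dimethoxyphenyl)propan-1-ol F6.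
- K2CO3 in MeOH would then remove only the aryl silyl ether and return the route to 14.

**Step 8.** The most likely failure is ionisation of the activated p-alkoxybenzylic alkoxyphosphonium ion, leading to E1 elimination to a stilbene or loss of stereospecificity. The fallback uses that ionisation deliberately and runs from 14 to 16. Treatment of 14 with 1 M HCl in THF/H2O would generate the benzylic cation, which the phenol captures under thermodynamic control to give the trans ring, while the same acid removes the acetal and the alkyl silyl ether. Step 9 then becomes unnecessary, and this fallback makes no new compound (F0).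

## Further compounds

F1 | step 6 | (E)-3-(3,4-dimethoxyphenyl)prop-2-en-1-yl methyl carbonate | COC(=O)OC/C=C/c1ccc(OC)c(OC)c1
F2 | step 6 | (S)-3-bromo-4-{[1-(3,4-dimethoxyphenyl)prop-2-en-1-yl]oxy}-5-methoxybenzaldehyde | COc1ccc([C@H](C=C)Oc2c(Br)cc(C=O)cc2OC)cc1OC
F3 | step 6 | (2S,3R)-2-(3,4-dimethoxyphenyl)-7-methoxy-3-{[(2,2,6,6-tetramethylpiperidin-1-yl)oxy]methyl}-2,3-dihydrobenzofuran-5-carbaldehyde | COc1ccc([C@H]2Oc3c(OC)cc(C=O)cc3[C@@H]2CON2C(C)(C)CCCC2(C)C)cc1OC
F4 | step 3 | diisopropyl [3-(tert-butyldimethylsilyloxy)prop-1-yn-1-yl]boronate | CC(C)OB(OC(C)C)C#CCO[Si](C)(C)C(C)(C)C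
F5 | step 3 | 3-(tert-butyldimethylsilyloxy)prop-1-yn-1-yl B(mac) boronic ester | CC(C)(C)[Si](C)(C)OCC#CB1O[C@@]2(C)c3cccc4cccc(c34)[C@@]2(C)O1
F6 | step 7 | (1R,2R)-3-(tert-butyldimethylsilyloxy)-2-[2-(tert-butyldimethylsilyloxy)-5-(1,3-dioxolan-2-yl)-3-methoxyphenyl]-1-(3,4-dimethoxyphenyl)propan-1-ol | COc1ccc([C@H](O)[C@@H](CO[Si](C)(C)C(C)(C)C)c2cc(C3OCCO3)cc(OC)c2O[Si](C)(C)C(C)(C)C)cc1OC
F0 | step 8 | none | none
A1 | alternative 1 | trans-2-(3,4-dimethoxyphenyl)-7-methoxy-3-(tetramethylpiperidinyloxymethyl)-2,3-dihydrobenzofuran-5-carbaldehyde | COc1ccc([C@H]2Oc3c(OC)cc(C=O)cc3[C@@H]2CON2C(C)(C)CCCC2(C)C)cc1OC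
A2 | alternative 1 | (S)-4-{[1-(3,4-dimethoxyphenyl)prop-2-en-1-yl]oxy}-3-iodo-5-methoxybenzaldehyde | COc1ccc([C@H](C=C)Oc2c(I)cc(C=O)cc2OC)cc1OC
A3 | alternative 2 | trans-2-(3,4-dimethoxyphenyl)-7-hydroxy-3,5-bis[(tert-butyldimethylsilyloxy)methyl]-2,3-dihydrobenzofuran | COc1ccc([C@H]2Oc3c(O)cc(CO[Si](C)(C)C(C)(C)C)cc3[C@@H]2CO[Si](C)(C)C(C)(C)C)cc1OC
A4 | alternative 2 | ethynyl ether of 3-(tert-butyldimethylsilyloxy)-2-{4-[(tert-butyldimethylsilyloxy)methyl]furan-2-yl}-1-(3,4-dimethoxyphenyl)propan-1-ol, configured as C2 and C3 of the target | COc1ccc([C@@H](OC#C)[C@@H](CO[Si](C)(C)C(C)(C)C)c2cc(CO[Si](C)(C)C(C)(C)C)co2)cc1OC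
A5 | alternative 3 | methyl trans-7-bromo-2-(3,4-dimethoxyphenyl)-3-[(triisopropylsilyloxy)methyl]-2,3-dihydrobenzofuran-5-carboxylate | COc1ccc([C@H]2Oc3c(Br)cc(C(=O)OC)cc3[C@@H]2CO[Si](C(C)C)(C(C)C)C(C)C)cc1OC
A6 | alternative 3 | methyl 3-bromocoumalate (methyl 3-bromo-2-oxo-2H-pyran-5-carboxylate) | COC(=O)C1=COC(=O)C(Br)=C1
A7 | alternative 3 | tert-butyldimethylsilyl ketene acetal of the trans lactone: (2S,3R)-5-(tert-butyldimethylsilyloxy)-2-(3,4-dimethoxyphenyl)-3-[(triisopropylsilyloxy)methyl]-2,3-dihydrofuran | COc1ccc([C@H]2OC(O[Si](C)(C)C(C)(C)C)=C[C@@H]2CO[Si](C(C)C)(C(C)C)C(C)C)cc1OC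
A8 | alternative 3 | (4R,5S)-5-(3,4-dimethoxyphenyl)-4-[(triisopropylsilyloxy)methyl]dihydrofuran-2(3H)-one (trans) | COc1ccc([C@H]2OC(=O)C[C@@H]2CO[Si](C(C)C)(C(C)C)C(C)C)cc1OC
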